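**Retrosynthetic overview**

1. Locants follow the open chain: C6 = ring CH, C7 = ring C(CH3)O, C8–C9 = ring CH2CH2, C10 = CHOH, C11 = quaternary ring carbon bearing the lactone C=O. After desilylation, the last disconnection is the C9–C10 bond (ring CH2 to carbinol carbon), made by a cobalt-catalysed CrCl2 Barbier-type addition of a 2-iodoethyl group on C7 to a formyl group on C11.
2. Enabling feature: the 1,4-dioxan-2-one ring (O–C6–C7–O–C(=O)–C11) holds C11 and C7 in a 1,4-relationship. The formyl group on C11 and the iodoethyl arm on C7 are cis and meet as the flagpole substituents of the boat, so the three-carbon bridge C8–C9–C10 turns the six-membered ring into the 6,8-dioxabicyclo[3.2.2]nonan-7-one.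
3. The quaternary C11 comes from face-selective alkylation of a malonate-type dioxanone with a Z-homoallylic iodide (chain trans to the C6 chain); the tert-butyl ester becomes the formyl carbon C10 and the ethenyl group becomes C8–C9.
4. The dioxanone comes from an anti-diol and tert-butyl bromoacetate; the diol comes from nerol by allylic oxidation, Sharpless epoxidation (the only catalyst-controlled step, sets C6 and C7) and a Payne/sulfonium-ylide cascade (inversion at C7, ethenyl = C8–C9).
5. Ring order: dioxanone first (step 10); oxepane and ε-lactone last, both in the one event of step 17. Stereochemical relay: C6/C7 → C11 → C10.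

Key step: step 17

Remark: the SMILES is read as (1R,2S,5R,9S) in the bicyclic numbering used below; TBS = tert-butyldimethylsilyl, TBDPS = tert-butyldiphenylsilyl, chain A = (3Z)-5-(TBDPS-oxy)-4-methylpent-3-en-1-yl (on C11), chain B = (3Z)-5-(TBDPS-oxy)-3-methylpent-3-en-1-yl (on C6).

**Side chain for C11 (steps 1–5)**

Step 1
Reactants: 1 3-(TBS-oxy)propanal; 2 ethyl 2-[bis(2,2,2-trifluoroethoxy)phosphoryl]propanoate
Product: 3 ethyl (2Z)-5-(TBS-oxy)-2-methylpent-2-enoate
Conditions: KN(SiMe3)2, 18-crown-6, THF, −78 °C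
Reagents that add atoms: none
Why: Still–Gennari olefination, in which the electron-poor phosphonate under dissociating conditions should give the Z-trisubstituted enoate (ester cis to the chain) and so fix the C14=C15 geometry.

Step 2
Reactants: 3 Z-enoate
Product: 4 (2Z)-5-(TBS-oxy)-2-methylpent-2-en-1-ol
Conditions: iBu2AlH, CH2Cl2, −78 °C
Reagents that add atoms: none
Why: 1,2-reduction of the conjugated ester by iBu2AlH should give the allylic alcohol without touching the alkene geometry or the silyl ether.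

Step 3
Reactants: 4 Z-allylic alcohol
Product: 5 (2Z)-5-(TBS-oxy)-1-(TBDPS-oxy)-2-methylpent-2-ene
Conditions: TBDPSCl, imidazole, CH2Cl2, 0 °C to rt
Reagents that add atoms: tert-butyl(chloro)diphenylsilane, CC(C)(C)[Si](Cl)(c1ccccc1)c1ccccc1
Why: Silylation of the primary allylic alcohol with the more acid-stable TBDPS group sets up the selective desilylation that follows.

Step 4
Reactants: 5 bis-silyl ether
Product: 6 (3Z)-5-(TBDPS-oxy)-4-methylpent-3-en-1-ol
Conditions: pyridinium p-toluenesulfonate (cat.), MeOH, rt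
Reagents that add atoms: none
Why: Mild acidic methanolysis should remove the primary TBS ether much faster than the TBDPS ether (selective desilylation).

Step 5
Reactants: 6 homoallylic alcohol
Product: 7 tert-butyl{[(2Z)-5-iodo-2-methylpent-2-en-1-yl]oxy}diphenylsilane
Conditions: I2, PPh3, imidazole, CH2Cl2, 0 °C
Reagents that add atoms: iodine, I-I
Why: Appel-type iodination, in which iodide displaces the alkoxyphosphonium by SN2 at the primary carbon.

**Main line from nerol (steps 6–18)**

Step 6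
Reactants: 8 nerol
Product: 9 neryl TBDPS ether
Conditions: TBDPSCl, imidazole, CH2Cl2, 0 °C to rt
Reagents that add atoms: tert-butyl(chloro)diphenylsilane, CC(C)(C)[Si](Cl)(c1ccccc1)c1ccccc1
Why: Silylation of the primary allylic alcohol; the Z-alkene of nerol becomes the C2=C3 alkene of the target unchanged.

Step 7
Reactants: 9 neryl TBDPS ether
Product: 10 (2E,6Z)-8-(TBDPS-oxy)-2,6-dimethylocta-2,6-dien-1-ol
Conditions: SeO2 (cat.), t-BuOOH, salicylic acid (cat.), CH2Cl2, rt, stopped at partial conversion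
Reagents that add atoms: tert-butyl hydroperoxide, CC(C)(C)OO (oxygen atom, relayed by SeO2)
Why: SeO2-catalysed allylic oxidation (ene reaction then [2,3]-sigmatropic shift) should attack the electron-rich terminal alkene at its E-methyl group and give the E-allylic alcohol, the alkene next to the silyloxy group being deactivated.

Step 8
Reactants: 10 E-allylic alcohol
Product: 11 [(2S,3S)-2-methyl-3-(chain B)oxiran-2-yl]methanol
Conditions: Ti(OiPr)4 (cat.), L-(+)-diethyl tartrate (cat.), t-BuOOH, 4 Å molecular sieves, CH2Cl2, −20 °C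
Reagents that add atoms: tert-butyl hydroperoxide, CC(C)(C)OO
Why: Sharpless asymmetric epoxidation touches only the free allylic alcohol, and L-(+)-diethyl tartrate should deliver oxygen to the face that gives the (2S,3S)-epoxide, which fixes C6 directly and C7 after the inversion in step 9.

Step 9
Reactants: 11 epoxy alcohol; 12 trimethylsulfonium iodide
Product: 14 (3R,4S,7Z)-9-(TBDPS-oxy)-3,7-dimethylnona-1,7-diene-3,4-diol, via Payne-rearranged terminal epoxide 13 (not isolated)
Conditions: 12 (4 equiv), n-BuLi (3.9 equiv), THF, −10 °C to rt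
Reagents that add atoms: none
Why: The alkoxide undergoes Payne rearrangement (intramolecular SN2 at C7 with inversion, C6 oxygen retained) to terminal epoxide 13, which dimethylsulfonium methylide opens at its CH2 group before eliminating dimethyl sulfide, so the known one-carbon homologation of epoxides to allylic alcohols should give the anti-diol with the ethenyl group as C8–C9.

Step 10
Reactants: 14 ethenyl diol; 15 tert-butyl bromoacetate
Product: 17 (5S,6R)-5-(chain B)-6-ethenyl-6-methyl-1,4-dioxan-2-one, via hydroxy tert-butyl ester 16 (not isolated)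
Conditions: NaH (2.2 equiv), Bu4NI (cat.), THF–DMF, 0 °C to 40 °C
Reagents that add atoms: none
Why: Williamson etherification should occur at the secondary alkoxide rather than the hindered tertiary allylic one, after which the tertiary alkoxide closes the six-membered lactone on the tert-butyl ester (6-exo-trig), an ester that resists intermolecular acyl transfer.

Step 11
Reactants: 17 dioxanone; 18 di-tert-butyl dicarbonate
Product: 19 tert-butyl (5R,6S)-5-ethenyl-5-methyl-3-oxo-6-(chain B)-1,4-dioxane-2-carboxylate (both C2 epimers)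
Conditions: LiN(SiMe3)2 (2.2 equiv), THF, −78 °C; 18; NH4Cl quench at −78 °C
Reagents that add atoms: none
Why: Claisen-type C-acylation of the lactone enolate gives the malonate-type lactone, the second equivalent of base taking up its acidic proton, and the low temperature should prevent Ireland–Claisen rearrangement of this allylic ester enolate; the C2 configuration is irrelevant because step 12 re-enolises it.

Step 12
Reactants: 19 malonate-type dioxanone; 7 Z-homoallylic iodide
Product: 20 tert-butyl (2R,5R,6S)-5-ethenyl-5-methyl-3-oxo-2-(chain A)-6-(chain B)-1,4-dioxane-2-carboxylate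
Conditions: Cs2CO3, DMF, rt to 40 °C
Reagents that add atoms: none
Why: SN2 alkylation of the caesium enolate, in which the iodide should add axially to the half-chair on the face opposite to chain B and the pseudoaxial ethenyl group (as in alkylations of chiral dioxanone and morpholinone templates), setting C11 with the ester cis to the ethenyl arm.

Step 13
Reactants: 20 alkylated dioxanone
Product: 22 tert-butyl (2R,5R,6S)-5-(2-hydroxyethyl)-5-methyl-3-oxo-2-(chain A)-6-(chain B)-1,4-dioxane-2-carboxylate, via B-alkyl-9-BBN adduct 21 (not isolated)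
Conditions: 9-BBN, THF, 0 °C to rt; then H2O2, aq. NaOAc, 0 °C to rt
Reagents that add atoms: 9-borabicyclo[3.3.1]nonane, B1C2CCCC1CCC2 (boron in 21 only); hydrogen peroxide, OO (oxygen of 22)
Why: 9-BBN should hydroborate the monosubstituted ethenyl group anti-Markovnikov and leave both trisubstituted alkenes alone, and buffered peroxide oxidation spares the lactone.

Step 14
Reactants: 22 primary alcohol
Product: 23 tert-butyl (2R,5R,6S)-5-(2-iodoethyl)-5-methyl-3-oxo-2-(chain A)-6-(chain B)-1,4-dioxane-2-carboxylate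
Conditions: I2, PPh3, imidazole, CH2Cl2, 0 °C
Reagents that add atoms: iodine, I-I
Why: Appel-type iodination of the unhindered primary alcohol by SN2, under neutral conditions that the lactone, ester and silyl ethers tolerate.

Step 15
Reactants: 23 iodo tert-butyl ester
Product: 25 (2R,5R,6S)-5-(2-iodoethyl)-5-methyl-3-oxo-2-(chain A)-6-(chain B)-1,4-dioxane-2-carboxylic acid, via trimethylsilyl ester 24 (not isolated)
Conditions: Me3SiOTf, 2,6-lutidine, CH2Cl2, 0 °C; then H2O
Reagents that add atoms: trimethylsilyl trifluoromethanesulfonate, C[Si](C)(C)OS(=O)(=O)C(F)(F)F (silyl group in 24 only)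
Why: Silyl-triflate cleavage of the tert-butyl ester with loss of 2-methylpropene should be faster than ionisation of the more hindered, β-oxygenated tertiary lactone, and the buffered conditions spare the TBDPS ethers and the iodide.

Step 16
Reactants: 25 carboxylic acid
Product: 27 (2R,5R,6S)-5-(2-iodoethyl)-5-methyl-3-oxo-2-(chain A)-6-(chain B)-1,4-dioxane-2-carbaldehyde, via acid chloride 26 (not isolated)
Conditions: (COCl)2, DMF (cat.), CH2Cl2, 0 °C; then LiAlH(OtBu)3, THF, −78 °C; used crude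
Reagents that add atoms: oxalyl chloride, O=C(Cl)C(=O)Cl (chlorine in 26 only)
Why: The hindered hydride LiAlH(OtBu)3 reduces an acid chloride to the aldehyde and stops there, leaving lactone and alkyl iodide untouched at −78 °C; the aldehyde has no α-hydrogen and cannot epimerise.

Step 17
Reactants: 27 iodo aldehyde
Product: 29 (1R,2S,5R,9S)-2-hydroxy-5-methyl-1-(chain A)-9-(chain B)-6,8-dioxabicyclo[3.2.2]nonan-7-one, via alkylchromium dichloride 28 (not isolated)
Conditions: CrCl2 (8 equiv), cobalt phthalocyanine (C32H16CoN8, cat.), DMF, rt, about 5 mM; aqueous work-up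
Reagents that add atoms: chromium dichloride, Cl[Cr]Cl (chromium in 28 only)
Why: CrCl2 reduces the cobalt phthalocyanine to a monovalent cobalt nucleophile that displaces the primary iodide; homolysis of the alkylcobalt and capture of the C9 radical by CrCl2 give alkylchromium 28 (trivalent chromium), which adds Grignard-fashion to the neighbouring formyl group. The closest known reaction type is the cobalt-catalysed variant of the Nozaki–Hiyama–Kishi (chromium Barbier) coupling of alkyl halides with aldehydes, used here intramolecularly. The new C9–C10 bond closes the oxepane (C10–C11–O–C6–C7–C8–C9) and the ε-lactone (C10–C11–C(=O)–O–C7–C8–C9) in the same event, each by 7-exo-trig attack on the exocyclic C=O, and turns the dioxanone into the 6,8-dioxabicyclo[3.2.2]nonan-7-one. C10 is the only new stereocentre: the tether fixes the direction of attack (anti to chain A), so its configuration follows from the formyl rotamer, and the rotamer that puts the oxygen on the flank of the lactone carbonyl should win because the chromium alkoxide is chelated there by the lactone C=O and stays clear of chain B on the other flank. Chemoselectivity for the aldehyde over the lactone, silyl ethers and trisubstituted alkenes is inherent in organochromium reagents, 28 has no β-leaving group to eliminate, and high dilution suppresses intermolecular addition.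

Step 18
Reactants: 29 bis-TBDPS ether
Product: 30 target, (1R,2S,5R,9S)-2-hydroxy-9-[(3Z)-5-hydroxy-3-methylpent-3-en-1-yl]-1-[(3Z)-5-hydroxy-4-methylpent-3-en-1-yl]-5-methyl-6,8-dioxabicyclo[3.2.2]nonan-7-one
Conditions: HF·pyridine, pyridine, THF, 0 °C to rt
Reagents that add atoms: none
Why: Buffered fluoride desilylation should free both allylic alcohols without opening the bridged β-hydroxy lactone or isomerising the Z-alkenes.

**Compound list**

1 | 3-[(tert-butyldimethylsilyl)oxy]propanal | O=CCCO[Si](C)(C)C(C)(C)C | starting material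
2 | ethyl 2-[bis(2,2,2-trifluoroethoxy)phosphoryl]propanoate | CCOC(=O)C(C)P(=O)(OCC(F)(F)F)OCC(F)(F)F | starting material
3 | ethyl (2Z)-5-(TBS-oxy)-2-methylpent-2-enoate | C/C(=C/CCO[Si](C)(C)C(C)(C)C)C(=O)OCC | intermediate
4 | (2Z)-5-(TBS-oxy)-2-methylpent-2-en-1-ol | C/C(=C/CCO[Si](C)(C)C(C)(C)C)CO | intermediate
5 | (2Z)-5-(TBS-oxy)-1-(TBDPS-oxy)-2-methylpent-2-ene | C/C(=C/CCO[Si](C)(C)C(C)(C)C)CO[Si](c1ccccc1)(c1ccccc1)C(C)(C)C | intermediate
6 | (3Z)-5-(TBDPS-oxy)-4-methylpent-3-en-1-ol | C/C(=C/CCO)CO[Si](c1ccccc1)(c1ccccc1)C(C)(C)C | intermediate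
7 | tert-butyl{[(2Z)-5-iodo-2-methylpent-2-en-1-yl]oxy}diphenylsilane | C/C(=C/CCI)CO[Si](c1ccccc1)(c1ccccc1)C(C)(C)C | intermediate
8 | nerol, (2Z)-3,7-dimethylocta-2,6-dien-1-ol | CC(C)=CCC/C(C)=C\CO | starting material
9 | tert-butyl{[(2Z)-3,7-dimethylocta-2,6-dien-1-yl]oxy}diphenylsilane | CC(C)=CCC/C(C)=C\CO[Si](c1ccccc1)(c1ccccc1)C(C)(C)C | intermediate
10 | (2E,6Z)-8-(TBDPS-oxy)-2,6-dimethylocta-2,6-dien-1-ol | OC/C(C)=C/CC/C(C)=C\CO[Si](c1ccccc1)(c1ccccc1)C(C)(C)C | intermediate
11 | [(2S,3S)-2-methyl-3-(chain B)oxiran-2-yl]methanol | OC[C@]1(C)O[C@H]1CC/C(C)=C\CO[Si](c1ccccc1)(c1ccccc1)C(C)(C)C | intermediate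
12 | trimethylsulfonium iodide | C[S+](C)C.[I-] | starting material
13 | (1S,4Z)-6-(TBDPS-oxy)-4-methyl-1-[(2R)-2-methyloxiran-2-yl]hex-4-en-1-ol | C[C@@]1(CO1)[C@@H](O)CC/C(C)=C\CO[Si](c1ccccc1)(c1ccccc1)C(C)(C)C | intermediate
14 | (3R,4S,7Z)-9-(TBDPS-oxy)-3,7-dimethylnona-1,7-diene-3,4-diol | C=C[C@@](C)(O)[C@@H](O)CC/C(C)=C\CO[Si](c1ccccc1)(c1ccccc1)C(C)(C)C | intermediate
15 | tert-butyl bromoacetate | CC(C)(C)OC(=O)CBr | starting material
16 | tert-butyl {[(3R,4S,7Z)-9-(TBDPS-oxy)-3-hydroxy-3,7-dimethylnona-1,7-dien-4-yl]oxy}acetate | C=C[C@@](C)(O)[C@@H](OCC(=O)OC(C)(C)C)CC/C(C)=C\CO[Si](c1ccccc1)(c1ccccc1)C(C)(C)C | intermediate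
17 | (5S,6R)-5-(chain B)-6-ethenyl-6-methyl-1,4-dioxan-2-one | O=C1CO[C@@H](CC/C(C)=C\CO[Si](c2ccccc2)(c2ccccc2)C(C)(C)C)[C@@](C)(C=C)O1 | intermediate
18 | di-tert-butyl dicarbonate | CC(C)(C)OC(=O)OC(=O)OC(C)(C)C | starting material
19 | tert-butyl (5R,6S)-5-ethenyl-5-methyl-3-oxo-6-(chain B)-1,4-dioxane-2-carboxylate, C2 epimers | CC(C)(C)OC(=O)C1O[C@@H](CC/C(C)=C\CO[Si](c2ccccc2)(c2ccccc2)C(C)(C)C)[C@@](C)(C=C)OC1=O | intermediate
20 | tert-butyl (2R,5R,6S)-5-ethenyl-5-methyl-3-oxo-2-(chain A)-6-(chain B)-1,4-dioxane-2-carboxylate | C/C(=C/CC[C@]1(C(=O)OC(C)(C)C)O[C@@H](CC/C(C)=C\CO[Si](c2ccccc2)(c2ccccc2)C(C)(C)C)[C@@](C)(C=C)OC1=O)CO[Si](c1ccccc1)(c1ccccc1)C(C)(C)C | intermediate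
21 | 9-BBN adduct of 20, boron on the terminal carbon of the former ethenyl group | C/C(=C/CC[C@]1(C(=O)OC(C)(C)C)O[C@@H](CC/C(C)=C\CO[Si](c2ccccc2)(c2ccccc2)C(C)(C)C)[C@@](C)(CCB2C3CCCC2CCC3)OC1=O)CO[Si](c1ccccc1)(c1ccccc1)C(C)(C)C | intermediate
22 | tert-butyl (2R,5R,6S)-5-(2-hydroxyethyl)-5-methyl-3-oxo-2-(chain A)-6-(chain B)-1,4-dioxane-2-carboxylate | C/C(=C/CC[C@]1(C(=O)OC(C)(C)C)O[C@@H](CC/C(C)=C\CO[Si](c2ccccc2)(c2ccccc2)C(C)(C)C)[C@@](C)(CCO)OC1=O)CO[Si](c1ccccc1)(c1ccccc1)C(C)(C)C | intermediate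
23 | tert-butyl (2R,5R,6S)-5-(2-iodoethyl)-5-methyl-3-oxo-2-(chain A)-6-(chain B)-1,4-dioxane-2-carboxylate | C/C(=C/CC[C@]1(C(=O)OC(C)(C)C)O[C@@H](CC/C(C)=C\CO[Si](c2ccccc2)(c2ccccc2)C(C)(C)C)[C@@](C)(CCI)OC1=O)CO[Si](c1ccccc1)(c1ccccc1)C(C)(C)C | intermediate
24 | trimethylsilyl ester of acid 25 (same configuration) | C/C(=C/CC[C@]1(C(=O)O[Si](C)(C)C)O[C@@H](CC/C(C)=C\CO[Si](c2ccccc2)(c2ccccc2)C(C)(C)C)[C@@](C)(CCI)OC1=O)CO[Si](c1ccccc1)(c1ccccc1)C(C)(C)C | intermediate
25 | (2R,5R,6S)-5-(2-iodoethyl)-5-methyl-3-oxo-2-(chain A)-6-(chain B)-1,4-dioxane-2-carboxylic acid | C/C(=C/CC[C@]1(C(=O)O)O[C@@H](CC/C(C)=C\CO[Si](c2ccccc2)(c2ccccc2)C(C)(C)C)[C@@](C)(CCI)OC1=O)CO[Si](c1ccccc1)(c1ccccc1)C(C)(C)C | intermediate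
26 | acid chloride of 25 (same configuration) | C/C(=C/CC[C@]1(C(=O)Cl)O[C@@H](CC/C(C)=C\CO[Si](c2ccccc2)(c2ccccc2)C(C)(C)C)[C@@](C)(CCI)OC1=O)CO[Si](c1ccccc1)(c1ccccc1)C(C)(C)C | intermediate
27 | (2R,5R,6S)-5-(2-iodoethyl)-5-methyl-3-oxo-2-(chain A)-6-(chain B)-1,4-dioxane-2-carbaldehyde | C/C(=C/CC[C@]1(C=O)O[C@@H](CC/C(C)=C\CO[Si](c2ccccc2)(c2ccccc2)C(C)(C)C)[C@@](C)(CCI)OC1=O)CO[Si](c1ccccc1)(c1ccccc1)C(C)(C)C | intermediate
28 | alkylchromium dichloride from 27 (C–I replaced by C–CrCl2, trivalent chromium, DMF-solvated) | C/C(=C/CC[C@]1(C=O)O[C@@H](CC/C(C)=C\CO[Si](c2ccccc2)(c2ccccc2)C(C)(C)C)[C@@](C)(CC[Cr](Cl)Cl)OC1=O)CO[Si](c1ccccc1)(c1ccccc1)C(C)(C)C | intermediate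
29 | (1R,2S,5R,9S)-2-hydroxy-5-methyl-1-(chain A)-9-(chain B)-6,8-dioxabicyclo[3.2.2]nonan-7-one | C/C(=C/CC[C@@]12O[C@@H](CC/C(C)=C\CO[Si](c3ccccc3)(c3ccccc3)C(C)(C)C)[C@@](C)(CC[C@@H]1O)OC2=O)CO[Si](c1ccccc1)(c1ccccc1)C(C)(C)C | intermediate
30 | (1R,2S,5R,9S)-2-hydroxy-9-[(3Z)-5-hydroxy-3-methylpent-3-en-1-yl]-1-[(3Z)-5-hydroxy-4-methylpent-3-en-1-yl]-5-methyl-6,8-dioxabicyclo[3.2.2]nonan-7-one | C/C(=C/CC[C@@]12O[C@@H](CC/C(C)=C\CO)[C@@](C)(CC[C@@H]1O)OC2=O)CO | target

**Totals and risks**

Total step count: 18. Longest linear sequence: 13 steps (steps 6–18, from nerol).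

Steps most likely to fail:

Step 17. The alkylchromium may be protonated, or the C9 radical reduced, before it reaches the hindered formyl group, giving loss of iodine without ring closure; the formyl group may also react through the other rotamer. Fallback: close the same bond reversibly with a removable activating group. Setting out from 27, AgNO2 in Et2O should give the nitro aldehyde F1. Catalytic DBU in THF at 0 °C should close it by intramolecular Henry addition to the bicyclic nitro alcohol F2, under thermodynamic control that places the hydroxyl on the less crowded lactone flank. Radical denitration (Bu3SnH, AIBN, toluene, reflux) then removes the nitro group and comes back to the route at 29.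

Step 9. Migration of the epoxide onto the fully substituted C7 may be slower than direct attack of the ylide at C6 of the trisubstituted epoxide, giving the regioisomeric allylic alcohol or incomplete conversion. Fallback: build the terminal epoxide stepwise by intramolecular oxygen delivery. Setting out from 11, PhNCO and Et3N give the phenylcarbamate F3. BF3·OEt2 in Et2O at −20 °C, then dilute H2SO4, should open the epoxide at C7 with inversion (5-exo) and give the cyclic carbonate F4. K2CO3 in MeOH gives the triol F5; TsCl, Et3N and catalytic Bu2SnO give the primary tosylate F6; K2CO3 in MeOH closes the epoxide and comes back to the route at 13, which is then treated in isolated form with the ylide of step 9 to reach 14.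

Step 12. E2 elimination of the homoallylic iodide, O-alkylation, or slow SN2 at the hindered alkoxymalonate carbanion may erode C-alkylation and its facial selectivity. Fallback: replace the SN2 step by conjugate addition and olefination. Setting out from 19, acrolein with catalytic DBU in CH2Cl2 at 0 °C should give the Michael adduct F7 with the same facial preference. Still–Gennari olefination with 2 (KN(SiMe3)2, 18-crown-6, THF, −78 °C) gives the Z-enoate F8. iBu2AlH at −78 °C should reduce the unhindered conjugated ester to the allylic alcohol F9 while the lactone and tert-butyl ester carbonyls on the fully substituted C11 are shielded. TBDPSCl and imidazole then come back to the route at 20.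

**Further compounds**

F1 | step 17 | (2R,5R,6S)-5-methyl-5-(2-nitroethyl)-3-oxo-2-(chain A)-6-(chain B)-1,4-dioxane-2-carbaldehyde | C/C(=C/CC[C@]1(C=O)O[C@@H](CC/C(C)=C\CO[Si](c2ccccc2)(c2ccccc2)C(C)(C)C)[C@@](C)(CC[N+](=O)[O-])OC1=O)CO[Si](c1ccccc1)(c1ccccc1)C(C)(C)C
F2 | step 17 | (1R,2S,5R,9S)-2-hydroxy-5-methyl-3-nitro-1-(chain A)-9-(chain B)-6,8-dioxabicyclo[3.2.2]nonan-7-one, C3 epimers | C/C(=C/CC[C@@]12O[C@@H](CC/C(C)=C\CO[Si](c3ccccc3)(c3ccccc3)C(C)(C)C)[C@@](C)(CC([N+](=O)[O-])[C@@H]1O)OC2=O)CO[Si](c1ccccc1)(c1ccccc1)C(C)(C)C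
F3 | step 9 | [(2S,3S)-2-methyl-3-(chain B)oxiran-2-yl]methyl N-phenylcarbamate | O=C(Nc1ccccc1)OC[C@]1(C)O[C@H]1CC/C(C)=C\CO[Si](c1ccccc1)(c1ccccc1)C(C)(C)C
F4 | step 9 | (4R)-4-[(1S,4Z)-6-(TBDPS-oxy)-1-hydroxy-4-methylhex-4-en-1-yl]-4-methyl-1,3-dioxolan-2-one | O=C1OC[C@@](C)(O1)[C@@H](O)CC/C(C)=C\CO[Si](c1ccccc1)(c1ccccc1)C(C)(C)C
F5 | step 9 | (2R,3S,6Z)-8-(TBDPS-oxy)-2,6-dimethyloct-6-ene-1,2,3-triol | OC[C@@](C)(O)[C@@H](O)CC/C(C)=C\CO[Si](c1ccccc1)(c1ccccc1)C(C)(C)C
F6 | step 9 | (2R,3S,6Z)-8-(TBDPS-oxy)-2,3-dihydroxy-2,6-dimethyloct-6-en-1-yl 4-methylbenzenesulfonate | Cc1ccc(cc1)S(=O)(=O)OC[C@@](C)(O)[C@@H](O)CC/C(C)=C\CO[Si](c1ccccc1)(c1ccccc1)C(C)(C)C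
F7 | step 12 | tert-butyl (2R,5R,6S)-5-ethenyl-5-methyl-3-oxo-2-(3-oxopropyl)-6-(chain B)-1,4-dioxane-2-carboxylate | O=CCC[C@]1(C(=O)OC(C)(C)C)O[C@@H](CC/C(C)=C\CO[Si](c2ccccc2)(c2ccccc2)C(C)(C)C)[C@@](C)(C=C)OC1=O
F8 | step 12 | ethyl (2Z)-5-[(2R,5R,6S)-2-(tert-butoxycarbonyl)-5-ethenyl-5-methyl-3-oxo-6-(chain B)-1,4-dioxan-2-yl]-2-methylpent-2-enoate | C/C(=C/CC[C@]1(C(=O)OC(C)(C)C)O[C@@H](CC/C(C)=C\CO[Si](c2ccccc2)(c2ccccc2)C(C)(C)C)[C@@](C)(C=C)OC1=O)C(=O)OCC
F9 | step 12 | tert-butyl (2R,5R,6S)-5-ethenyl-2-[(3Z)-5-hydroxy-4-methylpent-3-en-1-yl]-5-methyl-3-oxo-6-(chain B)-1,4-dioxane-2-carboxylate | C/C(=C/CC[C@]1(C(=O)OC(C)(C)C)O[C@@H](CC/C(C)=C\CO[Si](c2ccccc2)(c2ccccc2)C(C)(C)C)[C@@](C)(C=C)OC1=O)CO
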